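**One-step world.** In a one-step world the electrophile in the flask is lost at k[nucleophile] per minute, and its turns add up as that rate over time. The nucleophile charge stands at 2.50 times the electrophile charge, so [nucleophile] sinks as it is used, and this is not a pseudo-first-order decay. As a rough rule I scale the turns with the nucleophile charged, other charges and time held. Dawn reads 11% of its electrophile at 20.0 min, so 2.21 is its turnover count, the natural logarithm of the charge over the electrophile left.

| setting | midnight | dawn | flask |
|---|---|---|---|
| electrophile | 11 mM (fed, over 4.0 min) | 11 mM (fed, over 4.0 min) | 11 mM (fed, over 4.0 min) |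
| nucleophile | 27.5 mM | 27.5 mM | 27.5 mM |
| free base | 11 mM | 22 mM | 11.0 mM |
| remark | the very flask that is asked about, followed so far | run made earlier |  |
| time |  |  | 20 min |

| run | time / min | electrophile / % | target / % |
|---|---|---|---|
| midnight | 0.833 | 19 | 2 |
| midnight | 1.50 | 32 | 8 |
| midnight | 2.50 | 50 | 14 |
| midnight | 3.00 | 57 | 18 |
| midnight | 4.00 | 68 | 30 |
| dawn | 1.50 | 33 | 4 |
| dawn | 3.00 | 54 | 22 |
| dawn | 6.00 | 50 | 46 |
| dawn | 10.0 | 30 | 72 |
| dawn | 20.0 | 11 | 88 |

(scatter of a reading: 1.5 percentage points)

- part of the electrophile that has reacted at 20 min
- share of the unused nucleophile that is free and not bound as protonated nucleophile, at 20 min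

**Two flasks.** Midnight, the flask asked about, and dawn charge the same electrophile and nucleophile, and dawn has twice the free base. At 1.50 min their electrophile readings differ by 1 percentage point, and at 3.00 min by 3 points, with a scatter of 1.5 points on each. The midnight base charge matches the electrophile charge. As a rough reckoning I carry dawn's count over and expect midnight to stand at 89.0% reacted at 20 min. This rests on one scattered dawn reading and on a comparison that ends at 3.00 min. The readings do not show how much nucleophile is bound, so I give no figure for the share free.

**The forecast.** The forecast gives 86% reacted and 82% free. Its reacted figure lies below mine, and of the share free it says: “The runs do not settle this”.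

**The result.** Midnight gives 89.8% reacted and 72.3% free, below the forecast's share.

    electrophile + nucleophile → acid set free + target (k = 8.10 M⁻¹ min⁻¹)
    electrophile + target → side product (k = 8.40 M⁻¹ min⁻¹)
    acid set free + free base ⇌ salt of the base (K = 1.70 × 10⁶ M⁻¹, k = 770 M⁻¹ min⁻¹)
    nucleophile + acid set free ⇌ protonated nucleophile, settled at all times (K = 8200 M⁻¹)
    crystals ⇌ target, rate k5*(cs5 - [target]) while solid is left; crystals form when [target] > cs5 (solubility = 0.220 mM, k = 14.0 min⁻¹)

**Counting again.** Midnight's count is 2.28, against the 2.21 read from dawn's scattered reading. A neighbouring flask with 11 mM of nucleophile gets a scaled count of 0.883, which leaves 41.4%, and it holds 43.4%. At 5.43 min in midnight, the half-life of electrophile by its reaction with nucleophile is 4.7 min, shorter than the 31 min of free base by the forward step with acid set free alone. At 20.0 min midnight still holds 56.8% of its free base beside 4.93 mM of protonated nucleophile.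

(The runs come from a simulation with constants of no real substance; the scatter is artificial.)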